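## The problem

The target 17 is a 2-arylchromen-4-one with no stereocentre, so the whole difficulty is one of position and order: six oxygen substituents must be placed and told apart. Ring A is a 1,2,3,5-tetraoxygenated benzene, open only at C6, and each oxygen has a different role: O1 closes ring C, C8 carries a methyl ether, C7 the prenyl ether and C5 a free hydroxyl. C3 of ring C carries a methoxy group, whereas the classical flavone syntheses deliver C3–H or C3–OH and leave an oxidation or a methylation for the finished heterocycle. The 3-methylbut-2-enyl ether is the fragile group: acids ionise it, hydrogenolysis cleaves or saturates it, peracids and hypochlorous acid attack its alkene, and strong heating invites a Claisen shift. It must therefore go on late, and everything after it must be mild. With no stereocentres there is no relay of configuration; the control elements are the hydrogen bond of a hydroxyl next to a carbonyl group (which sets the 5-OH apart from the 7-OH, and one hydroxyl of the starting aldehyde apart from the other two) and a protecting group on the 4'-OH, which has no such bias. The feature that opens the key step is that C3 is a single carbon, already bearing its methoxy group, between two carbons that both sit at the carboxylic acid oxidation level in an O-aroylsalicylate: C4, the carboxyl carbon on C4a, and C2, the ester carbonyl carbon joining O1 to ring B. A methoxymethylene ylide can be stitched in between them, by acylation on one side and carbonyl olefination on the other.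

## Retrosynthesis

**End game, 17 ⇐ 16 ⇐ 15 ⇐ 14.** The last bonds cut are the Si–O bond at C4' (16), the O7–prenyl bond (15) and the two benzyl C–O bonds at O5 and O7 (14). Carrying the prenyl ether through the route instead would expose it to N-bromosuccinimide and to chlorite, and it could not coexist with benzyl removal. Benzyl ethers on O5 and O7 come off together, and the chelated 5-OH then stays out of the alkylation. The 4'-oxygen carries a triisopropylsilyl group rather than a smaller silyl group, so that it outlasts carbonate in the alkylation and the silanolate set free in the key step, yet falls to fluoride without harm to the allylic ether. The forward steps must spare the C2=C3 enol ether on hydrogenolysis and must alkylate O7 only.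

**Key disconnection, 14 ⇐ 10 + 12 (from 11), through 13.** The C3–C4 bond and the C2=C3 bond are cut together, which removes C3 with its methoxy group as ylide 12 and leaves the silyl O-aroylsalicylate 10. The neighbouring cut at C2–C3 alone (diketone route from a methoxymethyl ketone on ring A) needs a hindered, fully substituted aryl ketone and a strongly basic or acidic cyclodehydration. The cut at O1–C2 through a chalcone gives C3–OH and tends toward aurones when the position next to the ketone is substituted. Precursor 10 is only a diester of two benzoic acids, with no C–C bond between the fragments. The forward reaction asks two things: the ylide must pick the silyl ester over the aryl ester, and the α-methoxy acyl ylide 13 must olefinate an ester carbonyl.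

**Precursor assembly, 10 ⇐ 9 ⇐ 8 ⇐ 4 + 7.** The Si–O bond of the silyl ester, the oxidation level of the carboxyl carbon and the aryl ester C–O bond are taken apart in turn. The carboxyl carbon is kept as a formyl group until the phenol is acylated: a free salicylic acid would not acylate cleanly at oxygen, and an alkyl ester could not be cleaved beside the aryl ester. The oxidation of 8 to 9 must be mild toward the aryl ester and the electron-rich ring.

**Ring A, 4 ⇐ 3 ⇐ 2 ⇐ 1.** The C–OMe bond at the future C8 is cut to C–Br and then to C–H, and the two benzyl ethers go back to 2,4,6-trihydroxybenzaldehyde 1. The neighbouring plan turns the formyl group into the methoxy oxygen by Baeyer–Villiger oxidation and brings the carboxyl carbon back by directed metalation. It costs an extra protecting group and puts benzyl ethers and two competing sites before butyllithium. Keeping the formyl carbon of 1 as C4 leaves a single C–O bond to make. The forward steps ask for bromination ortho to the chelated hydroxyl and for copper-mediated methoxylation at a flanked position.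

**Ring B acid, 7 ⇐ 5.** The aryl Si–O bond is cut, leading to vanillic acid 5; the bis-silyl compound 6 is passed through without isolation.

## Roads not taken

**Alternative 1:** Ring C is cut at C3–C4 and O1–C8a. The lithium enolate of a ring B methoxymethyl ketone would be C-acylated by a difluorinated anisoyl chloride, and the diketone enolate oxygen would displace the fluoride ortho to the new ketone, giving A1 in one flask.
- Merits: two simple fragments, high convergence, both the 3- and 8-methoxy groups in place, and a fluorine at C7 as a handle for substitution by prenyl alkoxide para to the C4 carbonyl.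
- Weak points: A1 has no oxygen at C5, so a carbonyl-directed C–H hydroxylation peri to the ketone is needed on an advanced flavone. The substitution at C7 by an allylic alkoxide competes with conjugate attack at C2 and with cleavage of the sulfonate. The first acylation must go to carbon, not oxygen.
- Comparison: this road is more convergent, avoids a moisture-sensitive silyl ester and a non-stabilised ylide, and its ring closure rests on better-tested ground. The chosen plan sets against it that every ring A oxygen is fixed before ring C exists, so only deprotection and one chelation-controlled alkylation remain afterwards.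

**Alternative 2:** Ring A is built last, with the C4a–C5 bond formed in the key step. A metalated 2-aryl-3-methoxypyran-4-one would add to a squarate-derived cyclobutenedione; heating the adduct opens it to a vinylketene, which closes by a 6π process onto the pyranone and tautomerises to the hydroquinone A2.
- Merits: the ring A oxygens come regiodefined, the prenyl ether is present from the start, the key step is neutral and thermal, and chelation of the 5-OH lets the 8-OH be methylated selectively.
- Weak points: it needs a fully substituted pyranone that is metalated next to the ring oxygen, and an unsymmetrical cyclobutenedione that must be attacked at one of two carbonyls. The prenyl ether is heated with a free ortho position. A2 is an air-sensitive hydroquinone whose methylation must outrun oxidation to the quinone.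
- Comparison: on the timing of the prenyl group this road is better, since no benzyl on/off sequence is needed. The chosen plan sets against it a commercial source of ring A and a single untested step instead of several selectivity questions.

**Alternative 3:** Ring C is cut at O1–C2 and traced to an aurone. The aurone dibromide would be opened by hydroxide to a phenoxide diketone, and the phenoxide displaces the benzylic bromide, expanding the furanone to the flavonol A3.
- Merits: this is long-established flavonol chemistry with robust reagents; for the ring closure alone it is the safer road, and it delivers the C3 oxygen.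
- Weak points: the benzofuranone needs the same tetraoxygenated ring A plus a two-carbon unit. Bromine meets a ring A whose only free position lies between two benzyloxy groups, so nuclear bromination competes. The 3-OH needs a separate methylation. A3 carries benzyl on the 4'-oxygen as well, so hydrogenolysis would free the 7-OH and 4'-OH together, and only a modest acidity difference would steer the prenylation.
- Comparison: the precedent is stronger here. The chosen plan sets against it direct delivery of C3–OMe, no electrophilic halogen on a fully built ring A, a 4'-oxygen that stays masked until the end, and fewer steps after the common salicylaldehyde.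

Key step: step 8

## Route

**Step 1**
Reactants: 1 2,4,6-trihydroxybenzaldehyde
Product: 2 2,4-bis(benzyloxy)-6-hydroxybenzaldehyde
Conditions: BnBr (2.05 equiv), K2CO3, DMF, 0 °C to rt
Reagents that add atoms: benzyl bromide, BrCc1ccccc1
Why: Williamson etherification; after the 4-OH and one ortho OH are alkylated, the remaining hydroxyl is held in a hydrogen bond to the formyl group and reacts much more slowly, so the dibenzyl ether should be the main product.

**Step 2**
Reactants: 2 2,4-bis(benzyloxy)-6-hydroxybenzaldehyde
Product: 3 4,6-bis(benzyloxy)-3-bromo-2-hydroxybenzaldehyde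
Conditions: NBS (1.0 equiv), i-Pr2NH (0.1 equiv), CH2Cl2, −20 to 0 °C
Reagents that add atoms: N-bromosuccinimide, O=C1CCC(=O)N1Br
Why: Electrophilic aromatic bromination; by analogy with the halogenation of 2-hydroxy-4,6-dialkoxyaryl ketones, bromine should enter ortho to the free chelated hydroxyl (flanked by OH and one OBn) and not the more shielded site between the two benzyloxy groups.

**Step 3**
Reactants: 3 4,6-bis(benzyloxy)-3-bromo-2-hydroxybenzaldehyde
Product: 4 4,6-bis(benzyloxy)-2-hydroxy-3-methoxybenzaldehyde
Conditions: NaOMe (5 equiv), CuBr (0.3 equiv), MeOH–DMF, 110 °C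
Reagents that add atoms: sodium methoxide (NaOMe), C[O-].[Na+]
Why: Copper-catalysed Ullmann-type methoxylation of an aryl bromide ortho to a phenoxide, the reaction type that converts bromovanillin into syringaldehyde; benzyl ethers are inert and the aldehyde is deactivated by the ortho phenoxide.

**Step 4**
Reactants: 5 vanillic acid
Product: 7 3-methoxy-4-(triisopropylsilyloxy)benzoic acid, via bis-silyl compound 6 (not isolated)
Conditions: i-Pr3SiCl (2.3 equiv), imidazole, DMF, rt; then K2CO3, MeOH–THF–H2O, 0 °C; citric acid to pH 4
Reagents that add atoms: triisopropylsilyl chloride, CC(C)[Si](Cl)(C(C)C)C(C)C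
Why: Exhaustive O-silylation followed by selective solvolysis of the silyl ester, which is far more labile than the hindered aryl silyl ether.

**Step 5**
Reactants: 4 4,6-bis(benzyloxy)-2-hydroxy-3-methoxybenzaldehyde; 7 3-methoxy-4-(triisopropylsilyloxy)benzoic acid
Product: 8 3,5-bis(benzyloxy)-2-formyl-6-methoxyphenyl 3-methoxy-4-(triisopropylsilyloxy)benzoate
Conditions: EDC·HCl (1.5 equiv), DMAP (0.3 equiv), CH2Cl2, rt
Reagents that add atoms: none
Why: Steglich esterification; the acylpyridinium ion from 7 should acylate the ortho-carbonyl phenol, as in the routine preparation of aryl esters of 2-hydroxyaryl ketones for flavone synthesis.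

**Step 6**
Reactants: 8 3,5-bis(benzyloxy)-2-formyl-6-methoxyphenyl 3-methoxy-4-(triisopropylsilyloxy)benzoate
Product: 9 4,6-bis(benzyloxy)-3-methoxy-2-[3-methoxy-4-(triisopropylsilyloxy)benzoyloxy]benzoic acid
Conditions: NaClO2, NaH2PO4, 2-methyl-2-butene (20 equiv), t-BuOH–THF–H2O, 0 °C to rt
Reagents that add atoms: sodium chlorite (NaClO2), [O-]Cl=O.[Na+]
Why: Pinnick oxidation; chlorous acid oxidises the aldehyde under buffered conditions that leave the aryl ester, benzyl ethers and silyl ether alone, and the excess alkene traps HOCl before it can chlorinate the electron-rich ring; a peracid is avoided because it would cause Dakin-type loss of the formyl carbon.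

**Step 7**
Reactants: 9 4,6-bis(benzyloxy)-3-methoxy-2-[3-methoxy-4-(triisopropylsilyloxy)benzoyloxy]benzoic acid
Product: 10 tert-butyldimethylsilyl 4,6-bis(benzyloxy)-3-methoxy-2-[3-methoxy-4-(triisopropylsilyloxy)benzoyloxy]benzoate
Conditions: t-BuMe2SiCl (1.2 equiv), imidazole (1.5 equiv), CH2Cl2, 0 °C to rt; filtration and evaporation without aqueous work-up
Reagents that add atoms: tert-butyldimethylsilyl chloride, CC(C)(C)[Si](C)(C)Cl
Why: Silyl esterification of a carboxylic acid under standard silyl chloride–imidazole conditions; the crude ester is used at once because silyl esters hydrolyse on silica.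

**Step 8**
Reactants: 10 tert-butyldimethylsilyl 4,6-bis(benzyloxy)-3-methoxy-2-[3-methoxy-4-(triisopropylsilyloxy)benzoyloxy]benzoate; 11 (methoxymethyl)triphenylphosphonium chloride
Product: 14 5,7-bis(benzyloxy)-3,8-dimethoxy-2-[3-methoxy-4-(triisopropylsilyloxy)phenyl]chromen-4-one, via (methoxymethylene)triphenylphosphorane 12 (not isolated), via methoxy acyl ylide 13 (not isolated)
Conditions: 11 (2.2 equiv), KN(SiMe3)2 (2.1 equiv), THF, 0 °C; added slowly to 10 in THF at −78 °C, then to rt; then reflux (toluene, 110 °C, if closure is slow)
Reagents that add atoms: none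
Why: Proposed new method: ylide 12 should add to the silyl ester carbonyl of 10 at −78 °C, silanolate leaves, and the α-methoxy acylphosphonium ion is deprotonated by the silanolate or by a second equivalent of 12 to acyl ylide 13, which forms C3–C4. On warming, the ylide carbon of 13 adds to the neighbouring aryl ester carbonyl in a 6-exo-trig closure, and the oxaphosphetane loses Ph3PO to give the C2=C3 bond inside ring C. The closest known reaction type is the acylation of (trimethylsilyl)methylenetriphenylphosphorane by silyl esters of O-aroylsalicylic acids followed by intramolecular ester-carbonyl Wittig olefination to flavones. New here is the α-methoxy ylide, which must be deprotonated instead of desilylated and must close to a tetrasubstituted enol ether. The methoxy group should raise the nucleophilicity of the acyl ylide, which favours closure, while its bulk opposes it, hence the option of heating in toluene. No stereocentre is formed and the alkene geometry is fixed by the ring. The step needs chemoselectivity between two ester carbonyls in the first event: the silyl ester is anhydride-like and twisted out of conjugation by its two ortho oxygens, whereas the vanilloyl carbonyl is deactivated by the para silyloxy group and sits on a doubly flanked phenol oxygen. Low temperature and slow addition of the ylide support this choice.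

**Step 9**
Reactants: 14 5,7-bis(benzyloxy)-3,8-dimethoxy-2-[3-methoxy-4-(triisopropylsilyloxy)phenyl]chromen-4-one
Product: 15 5,7-dihydroxy-3,8-dimethoxy-2-[3-methoxy-4-(triisopropylsilyloxy)phenyl]chromen-4-one
Conditions: H2 (1 atm), Pd/C, EtOAc–THF, rt
Reagents that add atoms: none
Why: Hydrogenolysis of aryl benzyl ethers; the tetrasubstituted, conjugated C2=C3 bond of a flavone and the aryl silyl ether are not reduced under these conditions.

**Step 10**
Reactants: 15 5,7-dihydroxy-3,8-dimethoxy-2-[3-methoxy-4-(triisopropylsilyloxy)phenyl]chromen-4-one
Product: 16 5-hydroxy-3,8-dimethoxy-2-[3-methoxy-4-(triisopropylsilyloxy)phenyl]-7-(3-methylbut-2-enyloxy)chromen-4-one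
Conditions: prenyl bromide (1.1 equiv), K2CO3 (1.2 equiv), acetone, rt to 40 °C
Reagents that add atoms: 1-bromo-3-methylbut-2-ene, CC(C)=CCBr
Why: Williamson etherification; the 7-OH is the acidic, unchelated phenol, whereas the 5-OH is tied to the C4 carbonyl by a hydrogen bond, the standard basis for selective 7-O-alkylation of 5,7-dihydroxyflavones.

**Step 11**
Reactants: 16 5-hydroxy-3,8-dimethoxy-2-[3-methoxy-4-(triisopropylsilyloxy)phenyl]-7-(3-methylbut-2-enyloxy)chromen-4-one
Product: 17 5,4'-dihydroxy-3,8,3'-trimethoxy-7-prenyloxyflavone
Conditions: Bu4NF (1.1 equiv), AcOH (1.1 equiv), THF, 0 °C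
Reagents that add atoms: none
Why: Fluoride-induced cleavage of an aryl silyl ether; buffering with acetic acid keeps the medium near neutral, so the prenyl ether and the pyranone are untouched.

## Compound list

1 | 2,4,6-trihydroxybenzaldehyde | O=Cc1c(O)cc(O)cc1O | starting material
2 | 2,4-bis(benzyloxy)-6-hydroxybenzaldehyde | O=Cc1c(O)cc(OCc2ccccc2)cc1OCc1ccccc1 | intermediate
3 | 4,6-bis(benzyloxy)-3-bromo-2-hydroxybenzaldehyde | O=Cc1c(O)c(Br)c(OCc2ccccc2)cc1OCc1ccccc1 | intermediate
4 | 4,6-bis(benzyloxy)-2-hydroxy-3-methoxybenzaldehyde | COc1c(O)c(C=O)c(OCc2ccccc2)cc1OCc1ccccc1 | intermediate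
5 | vanillic acid | COc1cc(C(=O)O)ccc1O | starting material
6 | triisopropylsilyl 3-methoxy-4-(triisopropylsilyloxy)benzoate | COc1cc(C(=O)O[Si](C(C)C)(C(C)C)C(C)C)ccc1O[Si](C(C)C)(C(C)C)C(C)C | intermediate
7 | 3-methoxy-4-(triisopropylsilyloxy)benzoic acid | COc1cc(C(=O)O)ccc1O[Si](C(C)C)(C(C)C)C(C)C | intermediate
8 | 3,5-bis(benzyloxy)-2-formyl-6-methoxyphenyl 3-methoxy-4-(triisopropylsilyloxy)benzoate | COc1cc(C(=O)Oc2c(OC)c(OCc3ccccc3)cc(OCc3ccccc3)c2C=O)ccc1O[Si](C(C)C)(C(C)C)C(C)C | intermediate
9 | 4,6-bis(benzyloxy)-3-methoxy-2-[3-methoxy-4-(triisopropylsilyloxy)benzoyloxy]benzoic acid | COc1cc(C(=O)Oc2c(OC)c(OCc3ccccc3)cc(OCc3ccccc3)c2C(=O)O)ccc1O[Si](C(C)C)(C(C)C)C(C)C | intermediate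
10 | tert-butyldimethylsilyl 4,6-bis(benzyloxy)-3-methoxy-2-[3-methoxy-4-(triisopropylsilyloxy)benzoyloxy]benzoate | COc1cc(C(=O)Oc2c(OC)c(OCc3ccccc3)cc(OCc3ccccc3)c2C(=O)O[Si](C)(C)C(C)(C)C)ccc1O[Si](C(C)C)(C(C)C)C(C)C | intermediate
11 | (methoxymethyl)triphenylphosphonium chloride | COC[P+](c1ccccc1)(c1ccccc1)c1ccccc1.[Cl-] | starting material
12 | (methoxymethylene)triphenylphosphorane | COC=P(c1ccccc1)(c1ccccc1)c1ccccc1 | intermediate
13 | 3,5-bis(benzyloxy)-6-methoxy-2-[2-methoxy-2-(triphenylphosphoranylidene)acetyl]phenyl 3-methoxy-4-(triisopropylsilyloxy)benzoate | COc1cc(C(=O)Oc2c(OC)c(OCc3ccccc3)cc(OCc3ccccc3)c2C(=O)C(OC)=P(c4ccccc4)(c4ccccc4)c4ccccc4)ccc1O[Si](C(C)C)(C(C)C)C(C)C | intermediate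
14 | 5,7-bis(benzyloxy)-3,8-dimethoxy-2-[3-methoxy-4-(triisopropylsilyloxy)phenyl]chromen-4-one | COc1cc(-c2oc3c(OC)c(OCc4ccccc4)cc(OCc4ccccc4)c3c(=O)c2OC)ccc1O[Si](C(C)C)(C(C)C)C(C)C | intermediate
15 | 5,7-dihydroxy-3,8-dimethoxy-2-[3-methoxy-4-(triisopropylsilyloxy)phenyl]chromen-4-one | COc1cc(-c2oc3c(OC)c(O)cc(O)c3c(=O)c2OC)ccc1O[Si](C(C)C)(C(C)C)C(C)C | intermediate
16 | 5-hydroxy-3,8-dimethoxy-2-[3-methoxy-4-(triisopropylsilyloxy)phenyl]-7-(3-methylbut-2-enyloxy)chromen-4-one | COc1cc(-c2oc3c(OC)c(OCC=C(C)C)cc(O)c3c(=O)c2OC)ccc1O[Si](C(C)C)(C(C)C)C(C)C | intermediate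
17 | 5,4'-dihydroxy-3,8,3'-trimethoxy-7-prenyloxyflavone | COc1cc(-c2oc3c(OC)c(OCC=C(C)C)cc(O)c3c(=O)c2OC)ccc1O | target

## Step count and risks

Total step count: 11. Longest linear sequence: 10 steps (1 to 17 through steps 1, 2, 3, 5, 6, 7, 8, 9, 10, 11); step 4 is the side branch.

**Step 8 (key step, proposed new method).** Three things may go wrong:
- The non-stabilised ylide may attack the aryl ester instead of the doubly flanked silyl ester, with loss of the aroyl group.
- The ylide may decay thermally before the hindered silyl ester is acylated.
- The fully substituted α-methoxy acyl ylide may fail to close onto the ester carbonyl, so that work-up returns a hydrolysed open-chain ketone.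

Fallback with known chemistry, setting out from 10 and coming back at 14:
- 10 is treated with (trimethylsilyl)methylenetriphenylphosphorane, the ylide for which this chemistry is established. This gives the acyl ylide 3,5-bis(benzyloxy)-6-methoxy-2-[2-(triphenylphosphoranylidene)acetyl]phenyl 3-methoxy-4-(triisopropylsilyloxy)benzoate F1.
- F1 closes on heating to the C3-unsubstituted flavone 5,7-bis(benzyloxy)-8-methoxy-2-[3-methoxy-4-(triisopropylsilyloxy)phenyl]chromen-4-one F2.
- Dimethyldioxirane in acetone–CH2Cl2 at 0 °C then gives the racemic cis-fused epoxide 5,7-bis(benzyloxy)-2,3-epoxy-8-methoxy-2-[3-methoxy-4-(triisopropylsilyloxy)phenyl]chroman-4-one F3.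
- A trace of TsOH opens F3 to the flavonol 5,7-bis(benzyloxy)-3-hydroxy-8-methoxy-2-[3-methoxy-4-(triisopropylsilyloxy)phenyl]chromen-4-one F4.
- Methylation of F4 (MeI, K2CO3, acetone) gives 14.

**Step 2 (with step 3).** Bromination may go to the position between the two benzyloxy groups or proceed to the dibromide, and in step 3 the bromide may be lost by reduction at the flanked site instead of being replaced by methoxide. The fallback is regiochemically unambiguous and halogen-free; it sets out from 2 and comes back at 4:
- The chelated hydroxyl is protected (MOMCl, i-Pr2NEt, CH2Cl2) as 2,4-bis(benzyloxy)-6-(methoxymethoxy)benzaldehyde F5.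
- Baeyer–Villiger oxidation (mCPBA, CH2Cl2) gives 2,4-bis(benzyloxy)-6-(methoxymethoxy)phenyl formate F6.
- Methanolysis (K2CO3, MeOH) gives 2,4-bis(benzyloxy)-6-(methoxymethoxy)phenol F7.
- Methylation (MeI, K2CO3, acetone) gives 1,5-bis(benzyloxy)-2-methoxy-3-(methoxymethoxy)benzene F8.
- Acid (HCl, MeOH, 40 °C) frees 3,5-bis(benzyloxy)-2-methoxyphenol F9.
- Magnesium-mediated ortho-formylation (MgCl2, Et3N, paraformaldehyde, MeCN, reflux) at the only free ortho position gives 4.

**Step 5.** The hydrogen-bonded, doubly flanked phenol may acylate slowly, so that the O-acylisourea rearranges to the N-acylurea. Fallback, setting out from 7 and coming back at 8: 7 is converted with oxalyl chloride and catalytic DMF into 3-methoxy-4-(triisopropylsilyloxy)benzoyl chloride F10, which is added to the preformed sodium phenoxide of 4 (NaH, THF, 0 °C) to give 8.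

**Step 10.** Carbonate may loosen the aryl silyl ether, which would then allow prenylation at the 4'-oxygen; C-alkylation at C6 or slow alkylation of the 5-OH may also occur. Fallback, setting out from 15 and coming back at 16: Mitsunobu etherification with 3-methylbut-2-en-1-ol (PPh3, diisopropyl azodicarboxylate, THF, 0 °C). No phenoxide is generated, and only the more acidic, unchelated 7-OH should react. This fallback makes no new compound (F0).

## Further compounds

F1 | step 8 | 3,5-bis(benzyloxy)-6-methoxy-2-[2-(triphenylphosphoranylidene)acetyl]phenyl 3-methoxy-4-(triisopropylsilyloxy)benzoate | COc1cc(C(=O)Oc2c(OC)c(OCc3ccccc3)cc(OCc3ccccc3)c2C(=O)C=P(c4ccccc4)(c4ccccc4)c4ccccc4)ccc1O[Si](C(C)C)(C(C)C)C(C)C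
F2 | step 8 | 5,7-bis(benzyloxy)-8-methoxy-2-[3-methoxy-4-(triisopropylsilyloxy)phenyl]chromen-4-one | COc1cc(-c2cc(=O)c3c(OCc4ccccc4)cc(OCc4ccccc4)c(OC)c3o2)ccc1O[Si](C(C)C)(C(C)C)C(C)C
F3 | step 8 | 5,7-bis(benzyloxy)-2,3-epoxy-8-methoxy-2-[3-methoxy-4-(triisopropylsilyloxy)phenyl]chroman-4-one (racemic, cis-fused; one enantiomer drawn) | COc1c(OCc2ccccc2)cc(OCc3ccccc3)c4c1O[C@@]5(c6ccc(O[Si](C(C)C)(C(C)C)C(C)C)c(OC)c6)O[C@H]5C4=O
F4 | step 8 | 5,7-bis(benzyloxy)-3-hydroxy-8-methoxy-2-[3-methoxy-4-(triisopropylsilyloxy)phenyl]chromen-4-one | COc1cc(-c2oc3c(OC)c(OCc4ccccc4)cc(OCc4ccccc4)c3c(=O)c2O)ccc1O[Si](C(C)C)(C(C)C)C(C)C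
F5 | step 2 | 2,4-bis(benzyloxy)-6-(methoxymethoxy)benzaldehyde | COCOc1cc(OCc2ccccc2)cc(OCc2ccccc2)c1C=O
F6 | step 2 | 2,4-bis(benzyloxy)-6-(methoxymethoxy)phenyl formate | COCOc1cc(OCc2ccccc2)cc(OCc2ccccc2)c1OC=O
F7 | step 2 | 2,4-bis(benzyloxy)-6-(methoxymethoxy)phenol | COCOc1cc(OCc2ccccc2)cc(OCc2ccccc2)c1O
F8 | step 2 | 1,5-bis(benzyloxy)-2-methoxy-3-(methoxymethoxy)benzene | COCOc1cc(OCc2ccccc2)cc(OCc2ccccc2)c1OC
F9 | step 2 | 3,5-bis(benzyloxy)-2-methoxyphenol | COc1c(O)cc(OCc2ccccc2)cc1OCc1ccccc1
F10 | step 5 | 3-methoxy-4-(triisopropylsilyloxy)benzoyl chloride | COc1cc(C(Cl)=O)ccc1O[Si](C(C)C)(C(C)C)C(C)C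
F0 | step 10 | none | none
A1 | alternative 1 | 7-fluoro-3,8-dimethoxy-2-[3-methoxy-4-(tosyloxy)phenyl]chromen-4-one | COc1cc(-c2oc3c(OC)c(F)ccc3c(=O)c2OC)ccc1OS(=O)(=O)c1ccc(C)cc1
A2 | alternative 2 | 5,8-dihydroxy-3-methoxy-2-(3-methoxy-4-pivaloyloxyphenyl)-7-(prenyloxy)chromen-4-one | COc1cc(-c2oc3c(O)c(OCC=C(C)C)cc(O)c3c(=O)c2OC)ccc1OC(=O)C(C)(C)C
A3 | alternative 3 | 5,7-bis(benzyloxy)-2-(4-benzyloxy-3-methoxyphenyl)-3-hydroxy-8-methoxychromen-4-one | COc1cc(-c2oc3c(OC)c(OCc4ccccc4)cc(OCc4ccccc4)c3c(=O)c2O)ccc1OCc1ccccc1
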